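The 14-membered ring is numbered from the acetoxy carbon (C1; ketones C4 and C11, CHMe C5, epoxide C9–C10, isopropylidene C12). Everything rests on disconnecting C3–C4: the C4 ketone, γ to the C1 oxygen, is carried as a C3≡C4 alkyne. Ring-closing alkyne metathesis closes the macrocycle and installs this latent ketone in one operation; the C1 hydroxyl later adds 5-endo to C4 only, and C5 stays a non-enolisable propargylic centre until then. The precursor is an open-chain, methyl-capped diyne carrying the C1 silyl ether, the C12 isopropylidene ketone, the C9–C10 epoxide and the C5 methyl centre.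

Key step: step 18

Remark: the C1 hydroxyl is carried as its triethylsilyl ether through the ring closure because alkylidyne catalysts are sensitive to protic groups, and commercial (R)-linalool and (S)-citronellal are assumed to be of high enantiomeric purity, which limits the purity at C1 and C5.

Step 1
Reactants: 1 (R)-linalool
Product: 2 triethyl{[(3R)-3,7-dimethylocta-1,6-dien-3-yl]oxy}silane
Conditions: TESOTf, 2,6-lutidine, CH2Cl2, −78 → 0 °C
Reagents that add atoms: triethylsilyl trifluoromethanesulfonate, CC[Si](CC)(CC)OS(=O)(=O)C(F)(F)F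
Why: Silyl triflate with a hindered pyridine silylates even a tertiary allylic alcohol (silyl ether formation), which masks the C1 oxygen against bromoetherification, organolithiums and the alkylidyne used later while the chiral-pool C1 centre is untouched.

Step 2
Reactants: 2 triethyl{[(3R)-3,7-dimethylocta-1,6-dien-3-yl]oxy}silane
Product: 4 (3R)-3,7-dimethyl-3-(triethylsilyloxy)oct-6-en-1-ol, via B-alkyl-9-BBN adduct 3 (not isolated)
Conditions: 9-BBN, THF, 0 °C → rt; then NaOH, H2O2, 0 °C
Reagents that add atoms: hydrogen peroxide, OO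
Why: Hydroboration–oxidation with 9-BBN is far faster at the monosubstituted vinyl group than at the trisubstituted alkene and places boron on the terminal carbon, so only the primary alcohol should form.

Step 3
Reactants: 4 (3R)-3,7-dimethyl-3-(triethylsilyloxy)oct-6-en-1-ol
Product: 5 (3R)-3,7-dimethyl-3-(triethylsilyloxy)oct-6-enal
Conditions: PhI(OAc)2, TEMPO (cat.), CH2Cl2, rt
Reagents that add atoms: none
Why: Oxoammonium-mediated (TEMPO) oxidation stops at the aldehyde and leaves the alkene and the tertiary silyl ether alone.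

Step 4
Reactants: 5 (3R)-3,7-dimethyl-3-(triethylsilyloxy)oct-6-enal
Product: 6 triethyl{[(4R)-1,1-dibromo-4,8-dimethylnona-1,7-dien-4-yl]oxy}silane
Conditions: CBr4, PPh3, Zn, CH2Cl2, 0 °C → rt
Reagents that add atoms: carbon tetrabromide, BrC(Br)(Br)Br
Why: Corey–Fuchs dibromomethylenation with the zinc-generated ylide converts the aldehyde to the 1,1-dibromoalkene under near-neutral conditions and adds the carbon of the future alkyne cap.

Step 5
Reactants: 6 triethyl{[(4R)-1,1-dibromo-4,8-dimethylnona-1,7-dien-4-yl]oxy}silane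
Product: 8 triethyl{[(5R)-5,9-dimethyldec-8-en-2-yn-5-yl]oxy}silane, via lithium acetylide 7 (not isolated)
Conditions: n-BuLi (2.1 equiv), THF, −78 → −20 °C; then MeI, → rt
Reagents that add atoms: iodomethane, CI
Why: In the second stage of the Corey–Fuchs sequence, bromine–lithium exchange and Fritsch–Buttenberg–Wiechell rearrangement give the lithium acetylide, which is C-methylated in the same flask to the 2-butynyl unit (C2–C3 plus cap) needed for metathesis.

Step 6
Reactants: 8 triethyl{[(5R)-5,9-dimethyldec-8-en-2-yn-5-yl]oxy}silane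
Product: 9 triethyl{[(5R)-8,9-dibromo-5,9-dimethyldec-2-yn-5-yl]oxy}silane (C8 epimers)
Conditions: Br2 (1.0 equiv), pyridine (cat.), CH2Cl2, −78 °C
Reagents that add atoms: bromine, BrBr
Why: Electrophilic anti-addition of bromine is much faster at the electron-rich trisubstituted alkene than at the dialkylalkyne, so one equivalent should give the vicinal dibromide, whose new CHBr centre forms unselectively and is destroyed in step 7.

Step 7
Reactants: 9 triethyl{[(5R)-8,9-dibromo-5,9-dimethyldec-2-yn-5-yl]oxy}silane (C8 epimers)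
Product: 10 triethyl{[(5R)-8-bromo-5,9-dimethyldec-8-en-2-yn-5-yl]oxy}silane
Conditions: DBU, DMF, 70 °C
Reagents that add atoms: none
Why: In this E2 dehydrobromination of a vicinal dibromide the hydrogen on the bromine-bearing carbon is the most acidic, and its loss with the tertiary bromide should give the fully substituted (Zaitsev) vinyl bromide that fixes the isopropylidene at C12.

Step 8
Reactants: 11 (S)-citronellal
Product: 13 (3S)-3,7-dimethyloct-6-en-1-yne, via enol nonaflate 12 (not isolated)
Conditions: nonafluorobutanesulfonyl fluoride, phosphazene base P2-Et (2.2 equiv), DMF, −30 °C → rt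
Reagents that add atoms: none
Why: One-pot dehydration of an enolisable aldehyde to a terminal alkyne proceeds by O-sulfonylation of the enolate and base-induced elimination of the alkenyl nonaflate; enolisation involves only C2, so the chiral-pool methyl centre (future C5) is retained.

Step 9
Reactants: 13 (3S)-3,7-dimethyloct-6-en-1-yne
Product: 15 (4S)-4,8-dimethylnon-7-en-2-yne, via lithium acetylide 14 (not isolated)
Conditions: n-BuLi, THF, −78 °C; then MeI, → rt
Reagents that add atoms: iodomethane, CI
Why: Deprotonation of the terminal alkyne and SN2 methylation of the acetylide give the methyl cap, and the acetylide stage protects the propargylic centre from base-induced isomerisation.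

Step 10
Reactants: 15 (4S)-4,8-dimethylnon-7-en-2-yne
Product: 18 (4S)-4-methylhept-5-yn-1-ol, via ozonide 16 (not isolated), via aldehyde 17 (not isolated)
Conditions: O3, CH2Cl2, Sudan III, −78 °C; PPh3, → rt; then NaBH4, MeOH, 0 °C
Reagents that add atoms: ozone, O=[O+][O-]
Why: Indicator-controlled ozonolysis cleaves the trisubstituted alkene much faster than the alkyne, and reductive work-up followed by borohydride reduction should deliver the primary alcohol carrying C6–C8.

Step 11
Reactants: 18 (4S)-4-methylhept-5-yn-1-ol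
Product: 19 (4S)-7-bromo-4-methylhept-2-yne
Conditions: CBr4, PPh3, CH2Cl2, 0 °C
Reagents that add atoms: carbon tetrabromide, BrC(Br)(Br)Br
Why: Appel bromination converts the primary alcohol to the bromide under neutral conditions without touching the alkyne or the remote stereocentre.

Step 12
Reactants: 19 (4S)-7-bromo-4-methylhept-2-yne and 20 ethyl but-2-ynoate
Product: 24 ethyl (2E,7S)-3,7-dimethyldec-2-en-8-ynoate, via Grignard reagent 21 (not isolated), via alkylcopper 22 (not isolated), via alkenylcopper 23 (not isolated)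
Conditions: Mg, THF, rt; CuBr·SMe2 (1.0 equiv), −45 °C; 20, −78 °C; MeOH, −78 °C
Reagents that add atoms: none
Why: The Grignard-derived organocopper adds syn across the ynoate at low temperature (carbocupration) and protonation with retention should give the (E)-trisubstituted enoate, the geometry required for the trans-type C9–C10 epoxide.

Step 13
Reactants: 24 ethyl (2E,7S)-3,7-dimethyldec-2-en-8-ynoate
Product: 25 (2E,7S)-3,7-dimethyldec-2-en-8-yn-1-ol
Conditions: DIBAL-H (2.2 equiv), CH2Cl2, −78 → 0 °C; aq. potassium sodium tartrate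
Reagents that add atoms: none
Why: Hydride (DIBAL-H) 1,2-reduction of the conjugated ester gives the allylic alcohol without touching the alkene or the alkyne.

Step 14
Reactants: 25 (2E,7S)-3,7-dimethyldec-2-en-8-yn-1-ol
Product: 26 [(2S,3S)-3-methyl-3-[(4S)-4-methylhept-5-yn-1-yl]oxiran-2-yl]methanol
Conditions: Ti(OiPr)4 (cat.), L-(+)-diethyl tartrate (cat.), t-BuOOH, 4 Å MS, CH2Cl2, −20 °C
Reagents that add atoms: tert-butyl hydroperoxide, CC(C)(C)OO
Why: In the Sharpless asymmetric epoxidation the titanium–L-(+)-tartrate complex delivers oxygen to the face of the (E)-allylic alcohol that gives the (2S,3S)-epoxide, which sets C9 (S) and C10 (R in the target) under reagent control irrespective of the remote C5 centre.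

Step 15
Reactants: 26 [(2S,3S)-3-methyl-3-[(4S)-4-methylhept-5-yn-1-yl]oxiran-2-yl]methanol
Product: 27 (2R,3S)-3-methyl-3-[(4S)-4-methylhept-5-yn-1-yl]oxirane-2-carbaldehyde
Conditions: PhI(OAc)2, TEMPO (cat.), CH2Cl2, rt; used crude
Reagents that add atoms: none
Why: TEMPO-mediated oxidation takes the primary epoxy alcohol to the epoxy aldehyde, whose α-carbon cannot enolise because it is part of the oxirane.

Step 16
Reactants: 10 triethyl{[(5R)-8-bromo-5,9-dimethyldec-8-en-2-yn-5-yl]oxy}silane and 27 (2R,3S)-3-methyl-3-[(4S)-4-methylhept-5-yn-1-yl]oxirane-2-carbaldehyde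
Product: 29 (5R)-5-methyl-1-[(2S,3S)-3-methyl-3-[(4S)-4-methylhept-5-yn-1-yl]oxiran-2-yl]-2-(propan-2-ylidene)-5-(triethylsilyloxy)non-7-yn-1-ol (C1 epimers), via vinyllithium 28 (not isolated)
Conditions: t-BuLi (2.0 equiv), Et2O, −78 °C; then 27, THF, −78 °C; H2O
Reagents that add atoms: none
Why: Bromine–lithium exchange gives the tetrasubstituted vinyllithium, whose 1,2-addition to the epoxy aldehyde forms the C11–C12 bond with the isopropylidene already in place; the carbinol centre forms as a mixture that is removed by oxidation in step 17.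

Step 17
Reactants: 29 (5R)-5-methyl-1-[(2S,3S)-3-methyl-3-[(4S)-4-methylhept-5-yn-1-yl]oxiran-2-yl]-2-(propan-2-ylidene)-5-(triethylsilyloxy)non-7-yn-1-ol (C1 epimers)
Product: 30 (5R)-5-methyl-1-[(2R,3S)-3-methyl-3-[(4S)-4-methylhept-5-yn-1-yl]oxiran-2-yl]-2-(propan-2-ylidene)-5-(triethylsilyloxy)non-7-yn-1-one
Conditions: Dess–Martin periodinane, pyridine, CH2Cl2, 0 °C → rt
Reagents that add atoms: none
Why: Dess–Martin oxidation of the hindered allylic carbinol under buffered, non-basic conditions gives the tetrasubstituted enone directly in its conjugated form, with no equilibration toward an isopropenyl isomer.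

Step 18
Reactants: 30 (5R)-5-methyl-1-[(2R,3S)-3-methyl-3-[(4S)-4-methylhept-5-yn-1-yl]oxiran-2-yl]-2-(propan-2-ylidene)-5-(triethylsilyloxy)non-7-yn-1-one
Product: 31 (1R,5S,9S,10R)-1,5,9-trimethyl-12-(propan-2-ylidene)-1-(triethylsilyloxy)-9,10-epoxycyclotetradec-3-yn-11-one
Conditions: [Mo(≡CC6H4-4-OMe)(OSiPh3)3] (10 mol%), powdered 5 Å MS, toluene (2 mM), rt → 60 °C
Reagents that add atoms: none
Why: The molybdenum alkylidyne adds across one 2-butynyl terminus to give a metallacyclobutadiene, cycloreversion releases but-2-yne and leaves a substrate-bound alkylidyne, and the same [2+2]/retro-[2+2] sequence at the second terminus forms the C3≡C4 bond and regenerates the catalyst. The closest known reaction type is ring-closing alkyne metathesis of bis(methylalkynes) with silanolate-ligated molybdenum alkylidynes, which is established for cycloalkynes of twelve or more ring atoms. The 14-membered carbocycle is closed by end-to-end macrocyclisation of the open chain; the linear C2–C3≡C4–C5 unit is nearly strain-free in a ring of this size, and high dilution together with trapping of but-2-yne on 5 Å sieves favours the monomeric ring over oligomers. No stereocentre is formed, and the propargylic C5 centre cannot epimerise under these neutral, aprotic conditions. The step needs chemoselectivity for the two alkynes over the tetrasubstituted C12 alkene, the C11 ketone and the oxirane, which is inherent to high-valent alkylidynes that do not engage alkenes, carbonyls or epoxides, and the silyl ether removes the only protic group that could protonate the alkylidyne.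

Step 19
Reactants: 31 (1R,5S,9S,10R)-1,5,9-trimethyl-12-(propan-2-ylidene)-1-(triethylsilyloxy)-9,10-epoxycyclotetradec-3-yn-11-one
Product: 32 (1R,5S,9S,10R)-1-hydroxy-1,5,9-trimethyl-12-(propan-2-ylidene)-9,10-epoxycyclotetradec-3-yn-11-one
Conditions: HF·pyridine, pyridine, THF, 0 °C → rt
Reagents that add atoms: none
Why: Buffered fluoride-mediated desilylation cleaves the tertiary triethylsilyl ether and frees the C1 hydroxyl without opening the epoxide or disturbing the enone.

Step 20
Reactants: 32 (1R,5S,9S,10R)-1-hydroxy-1,5,9-trimethyl-12-(propan-2-ylidene)-9,10-epoxycyclotetradec-3-yn-11-one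
Product: 34 (1R,5S,9S,10R)-1-hydroxy-1,5,9-trimethyl-12-(propan-2-ylidene)-9,10-epoxycyclotetradecane-4,11-dione, via bridged enol ether 33 (not isolated)
Conditions: [(JohnPhos)Au(MeCN)]SbF6 (5 mol%), THF/H2O (20:1), rt; then PPTS (cat.), rt
Reagents that add atoms: water, O
Why: Cationic gold(I) activates the ring alkyne for 5-endo-dig hydroalkoxylation by the homopropargylic C1 hydroxyl, which can reach only C4, and the cyclic enol ether is hydrolysed in the wet, mildly acidic medium to the C4 ketone (a net regioselective alkyne hydration) without enolisation toward C5.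

Step 21
Reactants: 34 (1R,5S,9S,10R)-1-hydroxy-1,5,9-trimethyl-12-(propan-2-ylidene)-9,10-epoxycyclotetradecane-4,11-dione
Product: 35 (1R,5S,9S,10R)-1,5,9-trimethyl-4,11-dioxo-12-(propan-2-ylidene)-9,10-epoxycyclotetradecyl acetate
Conditions: Ac2O, DMAP, Et3N, CH2Cl2, rt
Reagents that add atoms: acetic anhydride, CC(=O)OC(C)=O
Why: DMAP-catalysed acylation acetylates the tertiary C1 alcohol of the open hydroxy ketone (any transannular hemiketal equilibrates through it) under mild base that should leave the C5 centre, the epoxy ketone and the enone untouched.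

Compound list
1 | (R)-linalool, (3R)-3,7-dimethylocta-1,6-dien-3-ol | CC(C)=CCC[C@@](C)(O)C=C | starting material
2 | triethyl{[(3R)-3,7-dimethylocta-1,6-dien-3-yl]oxy}silane | CC(C)=CCC[C@@](C)(O[Si](CC)(CC)CC)C=C | intermediate
3 | 9-[(3S)-3,7-dimethyl-3-(triethylsilyloxy)oct-6-en-1-yl]-9-borabicyclo[3.3.1]nonane (same spatial arrangement as 2; descriptor changes by priority) | CC(C)=CCC[C@@](C)(O[Si](CC)(CC)CC)CCB1C2CCCC1CCC2 | intermediate
4 | (3R)-3,7-dimethyl-3-(triethylsilyloxy)oct-6-en-1-ol | CC(C)=CCC[C@@](C)(O[Si](CC)(CC)CC)CCO | intermediate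
5 | (3R)-3,7-dimethyl-3-(triethylsilyloxy)oct-6-enal | CC(C)=CCC[C@@](C)(O[Si](CC)(CC)CC)CC=O | intermediate
6 | triethyl{[(4R)-1,1-dibromo-4,8-dimethylnona-1,7-dien-4-yl]oxy}silane | CC(C)=CCC[C@@](C)(O[Si](CC)(CC)CC)CC=C(Br)Br | intermediate
7 | [(4R)-4,8-dimethyl-4-(triethylsilyloxy)non-7-en-1-yn-1-yl]lithium | [Li]C#CC[C@](C)(O[Si](CC)(CC)CC)CCC=C(C)C | intermediate
8 | triethyl{[(5R)-5,9-dimethyldec-8-en-2-yn-5-yl]oxy}silane | CC#CC[C@](C)(O[Si](CC)(CC)CC)CCC=C(C)C | intermediate
9 | triethyl{[(5R)-8,9-dibromo-5,9-dimethyldec-2-yn-5-yl]oxy}silane (C8 epimers) | CC#CC[C@](C)(O[Si](CC)(CC)CC)CCC(Br)C(C)(C)Br | intermediate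
10 | triethyl{[(5R)-8-bromo-5,9-dimethyldec-8-en-2-yn-5-yl]oxy}silane | CC#CC[C@](C)(O[Si](CC)(CC)CC)CCC(Br)=C(C)C | intermediate
11 | (S)-citronellal, (3S)-3,7-dimethyloct-6-enal | O=CC[C@@H](C)CCC=C(C)C | starting material
12 | (3S)-3,7-dimethylocta-1,6-dien-1-yl nonafluorobutane-1-sulfonate (E/Z mixture) | CC(C)=CCC[C@H](C)C=COS(=O)(=O)C(F)(F)C(F)(F)C(F)(F)C(F)(F)F | intermediate
13 | (3S)-3,7-dimethyloct-6-en-1-yne | C#C[C@@H](C)CCC=C(C)C | intermediate
14 | [(3S)-3,7-dimethyloct-6-en-1-yn-1-yl]lithium | [Li]C#C[C@@H](C)CCC=C(C)C | intermediate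
15 | (4S)-4,8-dimethylnon-7-en-2-yne | CC#C[C@@H](C)CCC=C(C)C | intermediate
16 | 3,3-dimethyl-5-[(3S)-3-methylhex-4-yn-1-yl]-1,2,4-trioxolane | CC#C[C@@H](C)CCC1OOC(C)(C)O1 | intermediate
17 | (4S)-4-methylhept-5-ynal | CC#C[C@@H](C)CCC=O | intermediate
18 | (4S)-4-methylhept-5-yn-1-ol | CC#C[C@@H](C)CCCO | intermediate
19 | (4S)-7-bromo-4-methylhept-2-yne | CC#C[C@@H](C)CCCBr | intermediate
20 | ethyl but-2-ynoate | CCOC(=O)C#CC | starting material
21 | [(4S)-4-methylhept-5-yn-1-yl]magnesium bromide | CC#C[C@@H](C)CCC[Mg]Br | intermediate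
22 | [(4S)-4-methylhept-5-yn-1-yl]copper(I), as its MgBr2/Me2S complex | CC#C[C@@H](C)CCC[Cu] | intermediate
23 | ethyl (2Z,7S)-2-cuprio-3,7-dimethyldec-2-en-8-ynoate | CCOC(=O)/C([Cu])=C(\C)CCC[C@H](C)C#CC | intermediate
24 | ethyl (2E,7S)-3,7-dimethyldec-2-en-8-ynoate | CCOC(=O)/C=C(\C)CCC[C@H](C)C#CC | intermediate
25 | (2E,7S)-3,7-dimethyldec-2-en-8-yn-1-ol | OC/C=C(\C)CCC[C@H](C)C#CC | intermediate
26 | [(2S,3S)-3-methyl-3-[(4S)-4-methylhept-5-yn-1-yl]oxiran-2-yl]methanol | OC[C@@H]1O[C@@]1(C)CCC[C@H](C)C#CC | intermediate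
27 | (2R,3S)-3-methyl-3-[(4S)-4-methylhept-5-yn-1-yl]oxirane-2-carbaldehyde | O=C[C@@H]1O[C@@]1(C)CCC[C@H](C)C#CC | intermediate
28 | [(6R)-2,6-dimethyl-6-(triethylsilyloxy)dec-2-en-8-yn-3-yl]lithium | CC#CC[C@](C)(O[Si](CC)(CC)CC)CCC([Li])=C(C)C | intermediate
29 | (5R)-5-methyl-1-[(2S,3S)-3-methyl-3-[(4S)-4-methylhept-5-yn-1-yl]oxiran-2-yl]-2-(propan-2-ylidene)-5-(triethylsilyloxy)non-7-yn-1-ol (C1 epimers) | CC#CC[C@](C)(O[Si](CC)(CC)CC)CCC(=C(C)C)C(O)[C@@H]1O[C@@]1(C)CCC[C@H](C)C#CC | intermediate
30 | (5R)-5-methyl-1-[(2R,3S)-3-methyl-3-[(4S)-4-methylhept-5-yn-1-yl]oxiran-2-yl]-2-(propan-2-ylidene)-5-(triethylsilyloxy)non-7-yn-1-one (seco-diyne, key-step precursor) | CC#CC[C@](C)(O[Si](CC)(CC)CC)CCC(=C(C)C)C(=O)[C@@H]1O[C@@]1(C)CCC[C@H](C)C#CC | intermediate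
31 | (1R,5S,9S,10R)-1,5,9-trimethyl-12-(propan-2-ylidene)-1-(triethylsilyloxy)-9,10-epoxycyclotetradec-3-yn-11-one (key-step product) | CC[Si](CC)(CC)O[C@@]1(C)CC#C[C@@H](C)CCC[C@]2(C)O[C@H]2C(=O)C(=C(C)C)CC1 | intermediate
32 | (1R,5S,9S,10R)-1-hydroxy-1,5,9-trimethyl-12-(propan-2-ylidene)-9,10-epoxycyclotetradec-3-yn-11-one | O[C@@]1(C)CC#C[C@@H](C)CCC[C@]2(C)O[C@H]2C(=O)C(=C(C)C)CC1 | intermediate
33 | (1R,5S,9S,10R)-1,4:9,10-diepoxy-1,5,9-trimethyl-12-(propan-2-ylidene)cyclotetradec-3-en-11-one (C1–O–C4 bridged 2,3-dihydrofuran) | C[C@@]12CC=C(O1)[C@@H](C)CCC[C@]3(C)O[C@H]3C(=O)C(=C(C)C)CC2 | intermediate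
34 | (1R,5S,9S,10R)-1-hydroxy-1,5,9-trimethyl-12-(propan-2-ylidene)-9,10-epoxycyclotetradecane-4,11-dione | O[C@@]1(C)CCC(=O)[C@@H](C)CCC[C@]2(C)O[C@H]2C(=O)C(=C(C)C)CC1 | intermediate
35 | (1R,5S,9S,10R)-1,5,9-trimethyl-4,11-dioxo-12-(propan-2-ylidene)-9,10-epoxycyclotetradecyl acetate | CC(=O)O[C@@]1(C)CCC(=O)[C@@H](C)CCC[C@]2(C)O[C@H]2C(=O)C(=C(C)C)CC1 | target

Total step count: 21 (steps 1–7 from 1, steps 8–15 from 11, steps 16–21 after fragment union).
Longest linear sequence: 14 steps (steps 8–21, from (S)-citronellal 11).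

Steps most likely to fail

Step 18. The alkylidyne may be deactivated by coordination to the Lewis-basic epoxy ketone and enone, or intermolecular metathesis may outrun ring closure and give oligomers. The fallback moves the ring closure to the carbinol oxidation level, so that the catalyst meets no carbonyl group. It sets out from 29. Silylation of the C11 hydroxyl (TESOTf, 2,6-lutidine, −78 °C) would give the seco bis(triethylsilyl) ether F1. Ring-closing alkyne metathesis of this carbonyl-free diyne would give the cyclic bis(triethylsilyl) ether F2. Global desilylation with HF·pyridine would give the cycloalkyne diol F3. Dess–Martin oxidation of its only oxidisable hydroxyl, the secondary allylic one, comes back to the route at 32.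

Step 7. Loss of HBr toward the methyl groups (giving an allylic bromide) or solvolysis of the tertiary bromide may erode the regioselectivity of the elimination. The fallback builds the tetrasubstituted vinyl electrophile regiospecifically from an enolate and sets out from 8. Epoxidation of the trisubstituted alkene with mCPBA would give the epoxide F4. Base-promoted epoxide-to-allylic-alcohol isomerisation with diethylaluminium 2,2,6,6-tetramethylpiperidide, by abstraction of a methyl hydrogen, would give the isopropenyl carbinol F5. Dess–Martin oxidation would give the isopropenyl ketone F6. 1,4-Reduction with L-Selectride and trapping of the regiodefined enolate with N-(5-chloro-2-pyridyl)triflimide would give the enol triflate F7. Nozaki–Hiyama–Kishi coupling of F7 with 27 (CrCl2, cat. NiCl2, DMF) comes back to the route at 29.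

Step 8. The strong base may isomerise the new alkyne toward an allene through the propargylic C–H, eroding the enantiomeric purity of the future C5, or the aldehyde may self-condense before O-sulfonylation. The fallback degrades the aldehyde by one carbon and then rebuilds the alkyne, and sets out from 11. Condensation with morpholine would give the enamine F8. Sensitised photo-oxygenation at −78 °C would cleave the enamine double bond, which is far more reactive toward singlet oxygen than the trisubstituted alkene, to give (2S)-2,6-dimethylhept-5-enal F9. Corey–Fuchs dibromomethylenation (CBr4, PPh3) would give the dibromoalkene F10. Treatment with n-BuLi and then MeI comes back to the route at 15.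

Further compounds
F1 | step 18 | (5R)-5-methyl-1-[(2S,3S)-3-methyl-3-[(4S)-4-methylhept-5-yn-1-yl]oxiran-2-yl]-2-(propan-2-ylidene)-1,5-bis(triethylsilyloxy)non-7-yne (C1 epimers) | CC#CC[C@](C)(O[Si](CC)(CC)CC)CCC(=C(C)C)C(O[Si](CC)(CC)CC)[C@@H]1O[C@@]1(C)CCC[C@H](C)C#CC
F2 | step 18 | (1R,5S,9S,10S)-1,5,9-trimethyl-12-(propan-2-ylidene)-1,11-bis(triethylsilyloxy)-9,10-epoxycyclotetradec-3-yne (C11 epimers) | CC[Si](CC)(CC)O[C@@]1(C)CC#C[C@@H](C)CCC[C@]2(C)O[C@H]2C(O[Si](CC)(CC)CC)C(=C(C)C)CC1
F3 | step 18 | (1R,5S,9S,10S)-1,5,9-trimethyl-12-(propan-2-ylidene)-9,10-epoxycyclotetradec-3-yne-1,11-diol (C11 epimers) | O[C@@]1(C)CC#C[C@@H](C)CCC[C@]2(C)O[C@H]2C(O)C(=C(C)C)CC1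
F4 | step 7 | triethyl{[(3R)-1-(3,3-dimethyloxiran-2-yl)-3-methylhept-5-yn-3-yl]oxy}silane (oxirane epimers) | CC#CC[C@](C)(O[Si](CC)(CC)CC)CCC1OC1(C)C
F5 | step 7 | (6R)-2,6-dimethyl-6-(triethylsilyloxy)dec-1-en-8-yn-3-ol (C3 epimers) | CC#CC[C@](C)(O[Si](CC)(CC)CC)CCC(O)C(C)=C
F6 | step 7 | (6R)-2,6-dimethyl-6-(triethylsilyloxy)dec-1-en-8-yn-3-one | CC#CC[C@](C)(O[Si](CC)(CC)CC)CCC(=O)C(C)=C
F7 | step 7 | (6R)-2,6-dimethyl-6-(triethylsilyloxy)dec-2-en-8-yn-3-yl trifluoromethanesulfonate | CC#CC[C@](C)(O[Si](CC)(CC)CC)CCC(OS(=O)(=O)C(F)(F)F)=C(C)C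
F8 | step 8 | 4-[(1E,3S)-3,7-dimethylocta-1,6-dien-1-yl]morpholine | CC(C)=CCC[C@H](C)/C=C/N1CCOCC1
F9 | step 8 | (2S)-2,6-dimethylhept-5-enal | O=C[C@@H](C)CCC=C(C)C
F10 | step 8 | (3S)-1,1-dibromo-3,7-dimethylocta-1,6-diene | BrC(Br)=C[C@@H](C)CCC=C(C)C
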